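- A flask that stops gaining D looks slow, but elm's D reads 21.1% at 1.33 h and 21.8% at 3.00 h, so its later hours added nothing beyond the scatter.

| setting | elm | maple | alder | oak | Tuesday's | Sunday's | Wednesday's | Friday's | Saturday's |
|---|---|---|---|---|---|---|---|---|---|
| E | 0.11 M | 0.11 M | 0.11 M | 0.14 M | 0.20 M | 0.30 M | 0.040 M | 0.11 M | 0.11 M |
| Z | 0.024 M | 0.12 M | 0.34 M | 0.132 M | 0.0600 M | 0.0600 M | 0.0300 M | 0.400 M | 0.132 M |
| remark | run made earlier | run made earlier | run made earlier | run made earlier |  |  |  |  |  |
| time |  |  |  |  | 4.0 h | 4.0 h | 4.0 h | 4.0 h | 4.0 h |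

| run | time / h | D / % | E / % |
|---|---|---|---|
| elm | 0.250 | 10.9 | 79.5 |
| elm | 0.667 | 18.4 | 64.4 |
| elm | 1.33 | 21.1 | 61.2 |
| elm | 2.00 | 22.7 | 62.0 |
| elm | 3.00 | 21.8 | 61.0 |
| maple | 0.250 | 24.3 | 58.1 |
| maple | 0.417 | 30.0 | 44.2 |
| maple | 0.833 | 44.7 | 29.3 |
| maple | 1.33 | 53.0 | 22.3 |
| maple | 3.00 | 64.0 | 13.3 |
| alder | 0.250 | 32.8 | 42.6 |
| alder | 0.417 | 43.9 | 31.0 |
| alder | 0.833 | 53.8 | 18.8 |
| alder | 1.33 | 62.7 | 14.5 |
| alder | 3.00 | 75.4 | 7.0 |
| oak | 0.250 | 26.9 | 51.2 |
| oak | 0.417 | 34.7 | 41.2 |
| oak | 0.833 | 45.0 | 27.3 |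
| oak | 1.33 | 51.1 | 18.5 |
| oak | 3.00 | 63.9 | 13.2 |

(each reading ± 1 percentage point)

- a reading or a percentage of D counts all its forms, free or not
- a reading of E is of its free form alone

- the flasks put in order of amount of D, in percent of the E charged, best first, at 4.0 h (Tuesday's / Sunday's / Wednesday's / Friday's / Saturday's)
- the amount of D, in percent of the E charged of the flask you put first, at 4.0 h
- the amount of D, in percent of the E charged of the flask you put last, at 4.0 h

- Before you spend hours on a flask, reckon its ceiling: the charged Z over the charged E, the most D that Z as limiting reagent allows if each D uses one Z. This gives 21.8% for elm, where the readings level off, and 20.0% for Sunday's.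
- Work with what is left: the fraction of Z remaining is one minus D over the ceiling, so a flask near its ceiling has little to gain from waiting.
- Tuesday's ceiling is 30.0%. It and Sunday's hold more E than elm did, so I expect both at their ceilings by 4.0 h and would not lengthen them.
- Wednesday's ceiling is 75.0%, but no earlier run is that dilute, so I place it third, on speed, without a number.
- The ceilings of Saturday's, 120%, and Friday's, 364%, lie beyond the E charged. I read those two from the runs instead: Saturday's somewhat above maple's 64.0% at 3.00 h, and Friday's above alder's 75.4%.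
- My low is Sunday's 20.0%, where the forecast prints 19.8%. The forecast gives Friday's > Saturday's > Wednesday's > Tuesday's > Sunday's with a top of 80%, for Friday's “like alder, 75% at 3 h, with more Z”.
- The flasks give Friday's > Saturday's > Wednesday's > Tuesday's > Sunday's, with 82.5% first and 20.0% last.

    E + D ⇌ J, settled at all times (K = 46.0 M⁻¹)
    E + Z → D, rate k2*[E]^1.5*[Z]^0.5 (k = 13.7 M⁻¹ h⁻¹)
    G ⇌ D, rate k3*(cs3 - [D]) while solid is left; crystals form when [D] > cs3 (solubility = 38.0 mM, k = 14.8 h⁻¹)

Sunday's stands at its ceiling of 20.0%, although its E reads 62.1% and J, the pair of E and D, reads 35.8%, each J counted as two; D is the same at 40.0 h. Tuesday's stands at 30.0% against 30.0%, its Z at 0% of its charge already at 2.00 h. Wednesday's, by contrast, has D at 52.1% under 75.0%, so one minus D over the ceiling leaves 30.5% of its Z at 4.0 h, and at 40.0 h its D stands at 75.0%.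

The runs were generated by integration with constants of no real substance; the scatter is artificial.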